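## Retrosynthetic overview

1. The last bond made is C1(ring A)–C(carbinol): a chiral-phosphoric-acid-catalysed allylboration of the ring B enal with a (cyclohexa-1,4-dienyl)methyl boronate. It sets the ring A and carbinol centres together and unveils the exocyclic methylene.
2. The ring A boronate comes from a dienyl triflate, made by one-carbon ring expansion of 2,2-dimethylcyclopent-3-enone: 1,2-shift of the quaternary allylic carbon in a β-oxido carbenoid, with the transposed enolate trapped as its triflate.
3. The cyclopentenone comes from ring-closing metathesis of the prenyl bromide/allyl cyanide adduct.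
4. The ring B enal comes from an alkyne (methylalumination, formaldehyde), which comes from a bicyclic bromo lactone, from methyl addition anti to bromine in a trans α-bromo ketone, from an enantioselective Diels–Alder adduct of a 2-silyloxybutadiene and methyl acrylate.
5. Ring order: five-membered ring by metathesis, then ring A by ring expansion; ring B by cycloaddition; the two rings are joined in the final step.

Assumption: the catalyst enantiomers in steps 6 and 12 are written by analogy with their reported facial preferences; if the sense proves opposite, the mirror-image catalyst is used.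

## Route

Step 1
Reactants: 1 prenyl bromide (1-bromo-3-methylbut-2-ene); 2 allyl cyanide (but-3-enenitrile)
Product: 5 3,3-dimethylhepta-1,6-dien-4-one, via prenylzinc bromide 3 (not isolated), via zinc ketiminate 4 (not isolated)
Conditions: Zn dust, LiCl, THF, 0 °C; then 2, 0 → 25 °C; cold 1 M aq citric acid, 0 °C
Reagents that add atoms: water, O
Why: Barbier/Blaise-type allylzincation of the nitrile, in which prenylzinc bromide attacks through its γ-carbon (SE2′) so the gem-dimethyl carbon ends next to the carbonyl, and cold mild-acid hydrolysis of the ketiminate gives the β,γ-unsaturated ketone without conjugation; no stereocentre.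

Step 2
Reactants: 5 3,3-dimethylhepta-1,6-dien-4-one
Product: 6 2,2-dimethylcyclopent-3-en-1-one
Conditions: second-generation Grubbs catalyst RuCl2(=CHPh)(PCy3)(H2IMes) (1 mol %), 1,4-benzoquinone (5 mol %), CH2Cl2, 40 °C
Reagents that add atoms: none
Why: Ring-closing metathesis of the two terminal vinyl groups to the five-membered ring (helped by the gem-dimethyl group) with loss of ethene, benzoquinone suppressing ruthenium hydride isomerisation of the β,γ-enone; no stereocentre.

Step 3
Reactants: 6 2,2-dimethylcyclopent-3-en-1-one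
Product: 9 3,3-dimethylcyclohexa-1,4-dien-1-yl trifluoromethanesulfonate, via lithium dibromomethyl alkoxide 7 (not isolated), via lithium dienolate 8 (not isolated)
Conditions: CH2Br2, lithium 2,2,6,6-tetramethylpiperidide, THF, −95 °C; add 6, −95 → −78 °C; n-BuLi, −78 → −20 °C; PhNTf2, −78 → 0 °C
Reagents that add atoms: dibromomethane, BrCBr; N-phenylbis(trifluoromethanesulfonimide), O=S(=O)(N(c1ccccc1)S(=O)(=O)C(F)(F)F)C(F)(F)F
Why: Proposed new method: a triflative β-oxido-carbenoid ring expansion of a β,γ-unsaturated α,α-dimethylcyclopentenone, in which LiCHBr2 adds to the ketone, Br–Li exchange gives the α-bromo-α-lithio alkoxide, the electron-rich quaternary allylic ring carbon migrates to the carbenoid carbon with loss of LiBr in preference to the CH2 (1,2-shift, five- to six-membered ring), the lithium enolate is born with its double bond towards the inserted CH (a regiochemistry that deprotonation cannot give), and PhNTf2 fixes it as the dienyl triflate; closest known reaction type is the Nozaki–Yamamoto ring enlargement of saturated cycloalkanones through β-oxido carbenoids with silyl or alkyl trapping of the enolate; no stereocentre.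

Step 4
Reactants: 9 3,3-dimethylcyclohexa-1,4-dien-1-yl trifluoromethanesulfonate
Product: 10 2-[(3,3-dimethylcyclohexa-1,4-dien-1-yl)methyl]-4,4,5,5-tetramethyl-1,3,2-dioxaborolane
Conditions: CH2(Bpin)2 (1.5 equiv), Pd[P(t-Bu)3]2 (5 mol %), KOH (8 M aq, 3 equiv), 1,4-dioxane, 25 °C
Reagents that add atoms: bis[(pinacolato)boryl]methane, CC1(C)OB(CB2OC(C)(C)C(C)(C)O2)OC1(C)C
Why: Suzuki–Miyaura coupling of the alkenyl triflate with the geminal diborylmethane, in which hydroxide activates one boron and only one C–B bond is used, gives the allylic boronate whose ring holds the γ-substituent trans to CH2B; no stereocentre.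

Step 5
Reactants: 11 methyl vinyl ketone (but-3-en-2-one)
Product: 12 2-(triisopropylsilyloxy)buta-1,3-diene
Conditions: TIPSOTf, Et3N, CH2Cl2, 0 → 25 °C
Reagents that add atoms: triisopropylsilyl trifluoromethanesulfonate, CC(C)[Si](OS(=O)(=O)C(F)(F)F)(C(C)C)C(C)C
Why: Soft enolisation and O-silylation of the enone gives the 2-silyloxydiene, the triisopropylsilyl group being chosen so that the enol ether survives the Lewis acid of step 6; no stereocentre.

Step 6
Reactants: 12 2-(triisopropylsilyloxy)buta-1,3-diene; 13 methyl acrylate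
Product: 14 methyl (1R)-4-(triisopropylsilyloxy)cyclohex-3-ene-1-carboxylate
Conditions: (S)-3,3-diphenyl-1-(2-methylphenyl)tetrahydropyrrolo[1,2-c][1,3,2]oxazaborole activated with HNTf2 (10 mol %), CH2Cl2, −40 → −20 °C
Reagents that add atoms: none
Why: Catalytic enantioselective Diels–Alder reaction (cationic oxazaborolidine, Corey type) in which the 2-silyloxy group gives the 1,4 adduct and the boron-bound acrylate is attacked on the face left open by the catalyst, setting C1 as R.

Step 7
Reactants: 14 methyl (1R)-4-(triisopropylsilyloxy)cyclohex-3-ene-1-carboxylate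
Product: 15 methyl (1R,3S)-3-bromo-4-oxocyclohexane-1-carboxylate
Conditions: NBS, NaHCO3, THF, −40 → 0 °C
Reagents that add atoms: N-bromosuccinimide, O=C1CCC(=O)N1Br
Why: Electrophilic α-bromination of the silyl enol ether, in which bromine attacks C3 axially on the half-chair that keeps the ester pseudo-equatorial, gives the trans (axial) α-bromo ketone, so 3S is set by substrate control from C1.

Step 8
Reactants: 15 methyl (1R,3S)-3-bromo-4-oxocyclohexane-1-carboxylate
Product: 16 methyl (1R,3S,4R)-3-bromo-4-hydroxy-4-methylcyclohexane-1-carboxylate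
Conditions: MeMgBr (1.1 equiv), Et2O/toluene, −78 °C; aq NH4Cl
Reagents that add atoms: methylmagnesium bromide, C[Mg]Br
Why: Grignard 1,2-addition under Cornforth–Felkin control, methyl entering anti to the axial C–Br bond (Br and OH cis) and fixing 4R while the activated α-bromo ketone outruns the ester; the diastereomer from the minor cis-bromo ketone is removed here by chromatography because it would converge on the enantiomer of 18.

Step 9
Reactants: 16 methyl (1R,3S,4R)-3-bromo-4-hydroxy-4-methylcyclohexane-1-carboxylate
Product: 18 (1R,4S,6S)-6-bromo-1-methyl-2-oxabicyclo[2.2.2]octan-3-one, via sodium alkoxide of the 1-epimeric ester 17 (not isolated)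
Conditions: NaH (1.2 equiv), THF, 0 → 25 °C
Reagents that add atoms: none
Why: Base-mediated epimerisation–lactonisation (stereoconvergent), in which the tertiary alkoxide reversibly epimerises the ester α-carbon and only the epimer with the carboxyl cis to the alkoxide can close to the bicyclic lactone, which leaves the equilibrium as sodium methoxide precipitates; this sets the ring B attachment carbon as S.

Step 10
Reactants: 18 (1R,4S,6S)-6-bromo-1-methyl-2-oxabicyclo[2.2.2]octan-3-one
Product: 20 (1R,2S,4S)-2-bromo-4-ethynyl-1-methylcyclohexan-1-ol, via lactol 19 (not isolated)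
Conditions: i-Bu2AlH (1.1 equiv), CH2Cl2, −78 °C; then MeOH, K2CO3, dimethyl (1-diazo-2-oxopropyl)phosphonate, 0 → 25 °C
Reagents that add atoms: dimethyl (1-diazo-2-oxopropyl)phosphonate, COP(=O)(OC)C(=[N+]=[N-])C(C)=O
Why: Half-reduction of the lactone to the lactol followed in one pot by Seyferth–Gilbert homologation with the Ohira–Bestmann reagent, which converts the open hydroxy aldehyde to the alkyne with retention at the α-carbon, the lactol resting state and the equatorial preference guarding that centre.

Step 11
Reactants: 20 (1R,2S,4S)-2-bromo-4-ethynyl-1-methylcyclohexan-1-ol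
Product: 22 (1R,2S,4S)-2-bromo-4-[(2E)-4-hydroxybut-2-en-2-yl]-1-methylcyclohexan-1-ol, via alkenylalane 21 (not isolated)
Conditions: Me3Al (4 equiv), Cp2ZrCl2 (20 mol %), H2O (1 equiv), CH2Cl2, −20 °C; evaporate; n-BuLi (1 equiv), THF, −78 °C; (CH2O)n, −78 → 25 °C
Reagents that add atoms: trimethylaluminium, C[Al](C)C; paraformaldehyde (formaldehyde unit), C=O
Why: Negishi zirconium-catalysed methylalumination (syn carbometalation, methyl to the internal carbon) gives the (E)-2-methylalkenylalane, whose ate complex is hydroxymethylated by formaldehyde with retention, fixing the E trisubstituted alkene; the tertiary alcohol is carried as its aluminium alkoxide.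

Step 12
Reactants: 22 (1R,2S,4S)-2-bromo-4-[(2E)-4-hydroxybut-2-en-2-yl]-1-methylcyclohexan-1-ol; 10 2-[(3,3-dimethylcyclohexa-1,4-dien-1-yl)methyl]-4,4,5,5-tetramethyl-1,3,2-dioxaborolane
Product: 24 (1R,2S,4S)-2-bromo-4-[(2E,4R)-4-[(1R)-6,6-dimethyl-2-methylidenecyclohex-4-en-1-yl]-4-hydroxybut-2-en-2-yl]-1-methylcyclohexan-1-ol, via enal 23 (not isolated)
Conditions: MnO2, CH2Cl2, 25 °C; filter, evaporate; then 10 (1.5 equiv), (S)-3,3′-bis(2,4,6-triisopropylphenyl)-1,1′-binaphthyl-2,2′-diyl hydrogen phosphate (5 mol %), 4 Å sieves, toluene, −30 → 0 °C; aq NaHCO3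
Reagents that add atoms: none
Why: Allylic oxidation, then chiral phosphoric acid catalysed allylboration (Antilla type) through a chair six-membered transition state, in which the ring-locked E-type γ-substituent gives the anti adduct and the catalyst directs attack to the Si face of the aldehyde; this sets the carbinol and the ring A carbon both R, and the allyl transposition creates the exocyclic methylene.

## Compound list

1 | prenyl bromide (1-bromo-3-methylbut-2-ene) | CC(C)=CCBr | starting material
2 | allyl cyanide (but-3-enenitrile) | C=CCC#N | starting material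
3 | prenylzinc bromide | CC(C)=CC[Zn]Br | intermediate
4 | bromozinc ketiminate of 3,3-dimethylhepta-1,6-dien-4-imine | C=CCC(=N[Zn]Br)C(C)(C)C=C | intermediate
5 | 3,3-dimethylhepta-1,6-dien-4-one | C=CCC(=O)C(C)(C)C=C | intermediate
6 | 2,2-dimethylcyclopent-3-en-1-one | CC1(C)C=CCC1=O | intermediate
7 | lithium 1-(dibromomethyl)-2,2-dimethylcyclopent-3-en-1-olate | [Li+].[O-]C1(C(Br)Br)CC=CC1(C)C | intermediate
8 | lithium 3,3-dimethylcyclohexa-1,4-dien-1-olate | [Li+].[O-]C1=CC(C)(C)C=CC1 | intermediate
9 | 3,3-dimethylcyclohexa-1,4-dien-1-yl trifluoromethanesulfonate | CC1(C)C=CCC(OS(=O)(=O)C(F)(F)F)=C1 | intermediate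
10 | 2-[(3,3-dimethylcyclohexa-1,4-dien-1-yl)methyl]-4,4,5,5-tetramethyl-1,3,2-dioxaborolane | CC1(C)C=CCC(CB2OC(C)(C)C(C)(C)O2)=C1 | intermediate
11 | methyl vinyl ketone (but-3-en-2-one) | CC(=O)C=C | starting material
12 | 2-(triisopropylsilyloxy)buta-1,3-diene | C=CC(=C)O[Si](C(C)C)(C(C)C)C(C)C | intermediate
13 | methyl acrylate | COC(=O)C=C | starting material
14 | methyl (1R)-4-(triisopropylsilyloxy)cyclohex-3-ene-1-carboxylate | COC(=O)[C@H]1CC=C(O[Si](C(C)C)(C(C)C)C(C)C)CC1 | intermediate
15 | methyl (1R,3S)-3-bromo-4-oxocyclohexane-1-carboxylate | COC(=O)[C@H]1C[C@H](Br)C(=O)CC1 | intermediate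
16 | methyl (1R,3S,4R)-3-bromo-4-hydroxy-4-methylcyclohexane-1-carboxylate | COC(=O)[C@H]1C[C@H](Br)[C@](C)(O)CC1 | intermediate
17 | sodium alkoxide of methyl (1S,3S,4R)-3-bromo-4-hydroxy-4-methylcyclohexane-1-carboxylate | [Na+].COC(=O)[C@@H]1C[C@H](Br)[C@](C)([O-])CC1 | intermediate
18 | (1R,4S,6S)-6-bromo-1-methyl-2-oxabicyclo[2.2.2]octan-3-one (Br syn to the lactone oxygen) | O=C1O[C@@]2(C)[C@@H](Br)C[C@@H]1CC2 | intermediate
19 | (1R,4S,6S)-6-bromo-1-methyl-2-oxabicyclo[2.2.2]octan-3-ol (lactol, both anomers) | OC1O[C@@]2(C)[C@@H](Br)C[C@@H]1CC2 | intermediate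
20 | (1R,2S,4S)-2-bromo-4-ethynyl-1-methylcyclohexan-1-ol | C#C[C@H]1CC[C@@](C)(O)[C@@H](Br)C1 | intermediate
21 | dimethyl[(1E)-2-(ring B)prop-1-en-1-yl]alane, tertiary oxygen as its dimethylaluminium alkoxide | C[Al](C)/C=C(\C)[C@H]1CC[C@@](C)(O[Al](C)C)[C@@H](Br)C1 | intermediate
22 | (1R,2S,4S)-2-bromo-4-[(2E)-4-hydroxybut-2-en-2-yl]-1-methylcyclohexan-1-ol | OC/C=C(\C)[C@H]1CC[C@@](C)(O)[C@@H](Br)C1 | intermediate
23 | (2E)-3-[(1S,3S,4R)-3-bromo-4-hydroxy-4-methylcyclohexyl]but-2-enal | O=C/C=C(\C)[C@H]1CC[C@@](C)(O)[C@@H](Br)C1 | intermediate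
24 | (1R,2S,4S)-2-bromo-4-[(2E,4R)-4-[(1R)-6,6-dimethyl-2-methylidenecyclohex-4-en-1-yl]-4-hydroxybut-2-en-2-yl]-1-methylcyclohexan-1-ol | C=C1CC=CC(C)(C)[C@@H]1[C@H](O)/C=C(\C)[C@H]1CC[C@@](C)(O)[C@@H](Br)C1 | target

## Step count and risks

Total steps: 12. Longest linear sequence: 8 (steps 5 to 12); the ring A branch is steps 1 to 4 and joins at step 12.

The three steps most likely to fail:

**Step 3 (the proposed new step).** The risks are enolisation of 6 by the carbenoid reagent, migration of the CH2 instead of the quaternary carbon, and incomplete O-triflation. The fallback sets out from 6 and comes back at 9, using a thionium-ion semipinacol of known type. Compound 6 is treated with bis(phenylsulfanyl)methyllithium (CeCl3, THF, −78 °C) to give 1-[bis(phenylsulfanyl)methyl]-2,2-dimethylcyclopent-3-en-1-ol F1. (CuOTf)2·C6H6 and i-Pr2NEt in benzene remove one thiolate, and the quaternary allylic carbon migrates to the thionium carbon, giving 3,3-dimethyl-2-(phenylsulfanyl)cyclohex-4-en-1-one F2. Reductive C–S cleavage with lithium naphthalenide (THF, −78 °C) regenerates enolate 8 regiospecifically, and PhNTf2 gives 9.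

**Step 9.** The risks are elimination or ring contraction of the bromohydrin alkoxide before the lactone closes. The fallback sets out from 16 and comes back at 20. Compound 16 is reduced with i-Bu2AlH (CH2Cl2, −78 °C) to (1R,3S,4R)-3-bromo-4-hydroxy-4-methylcyclohexane-1-carbaldehyde F3. DBU in MeOH equilibrates it with its 1-epimer (1S,3S,4R)-3-bromo-4-hydroxy-4-methylcyclohexane-1-carbaldehyde F4, the open form of lactol 19, in which the formyl group is equatorial and favoured. Ohira–Bestmann homologation of the equilibrating mixture (K2CO3, MeOH) gives 20; the minor 4-epimeric alkyne is removed by chromatography and the selectivity is only moderate.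

**Step 12.** The γ-carbon of 10 sits next to a quaternary centre, so the allylboration may be slow or poorly face-selective. The fallback sets out from 6 and 22 and comes back at 24, making the bond as an aldol bond instead. Compound 6 is ring-expanded as in step 3, but enolate 8 is quenched with Me3SiCl to give [(3,3-dimethylcyclohexa-1,4-dien-1-yl)oxy]trimethylsilane F5. Compound 22 is oxidised with MnO2 and 23 is isolated. SiCl4 with Denmark's binaphthyldiamine-derived bisphosphoramide (5 mol %) and i-Pr2NEt in CH2Cl2 at −78 °C gives the anti aldol (2R)-2-[(1R,2E)-3-[(1S,3S,4R)-3-bromo-4-hydroxy-4-methylcyclohexyl]-1-hydroxybut-2-en-1-yl]-3,3-dimethylcyclohex-4-en-1-one F6. Methylenation with Cp2TiMe2 (toluene, 65 °C) gives 24.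

## Further compounds

F1 | step 3 | 1-[bis(phenylsulfanyl)methyl]-2,2-dimethylcyclopent-3-en-1-ol | OC1(C(Sc2ccccc2)Sc2ccccc2)CC=CC1(C)C
F2 | step 3 | 3,3-dimethyl-2-(phenylsulfanyl)cyclohex-4-en-1-one | O=C1CC=CC(C)(C)C1Sc1ccccc1
F3 | step 9 | (1R,3S,4R)-3-bromo-4-hydroxy-4-methylcyclohexane-1-carbaldehyde | O=C[C@H]1C[C@H](Br)[C@](C)(O)CC1
F4 | step 9 | (1S,3S,4R)-3-bromo-4-hydroxy-4-methylcyclohexane-1-carbaldehyde | O=C[C@@H]1C[C@H](Br)[C@](C)(O)CC1
F5 | step 12 | [(3,3-dimethylcyclohexa-1,4-dien-1-yl)oxy]trimethylsilane | C[Si](C)(C)OC1=CC(C)(C)C=CC1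
F6 | step 12 | (2R)-2-[(1R,2E)-3-[(1S,3S,4R)-3-bromo-4-hydroxy-4-methylcyclohexyl]-1-hydroxybut-2-en-1-yl]-3,3-dimethylcyclohex-4-en-1-one | O=C1CC=CC(C)(C)[C@@H]1[C@H](O)/C=C(\C)[C@H]1CC[C@@](C)(O)[C@@H](Br)C1
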